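## Retrosynthetic overview

1. The 8,9-epoxide comes from a hydroxyl-directed epoxidation of a (Z)-cyclononenol; the nine-membered ring is closed by ring-closing metathesis at C8=C9.
2. The butenolide comes from acid-triggered lactonisation of a (Z)-γ-hydroxy enoate set free from an acetonide.
3. Key disconnection C4a–C11a: an Ireland–Claisen [3,3] rearrangement of an allylic ester sets both ring stereocentres and the C4=C12 olefin, with chirality relayed from the C12 carbinol.
4. The Claisen ester is assembled from a Z-allylic alcohol (ynoate from (S)-linalool 1 plus aldehyde from 2,3-O-isopropylidene-D-erythronolactone 2) and 3-methylidenehex-5-enoic acid (from 3-chloro-2-(chloromethyl)prop-1-ene 3).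
5. Ring order: dioxolane (bought, later removed), then butenolide, then nine-membered carbocycle, then oxirane.

Assumption: (S)-(+)-linalool is bought in high enantiomeric purity; atoms are labelled by xenicane numbering (C1 = CH2OH carbon, C3 = lactone C=O, C4 = butenolide α-carbon, C4a/C11a = ring CH bearing butenolide/CH2OH, C7 = carbinol, C8/C9 = oxirane, C11 = methylidene-bearing carbon, C12 = butenolide β-CH, C13 = butenolide O–CH, C14 = CHOH, C15 = CMe2OH).

## Route

Step 1
Reactants: 1 (S)-(+)-linalool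
Product: 5 (5S)-5-ethenyl-5-methyloxolan-2-ol (lactol of (4S)-4-hydroxy-4-methylhex-5-enal), via secondary ozonide 4 (not isolated)
Conditions: O3 (1.0 equiv, Sudan Red 7B end-point), CH2Cl2, −78 °C; Me2S, −78 °C → rt
Reagents that add atoms: ozone, [O-][O+]=O
Why: Chemoselective ozonolysis (Criegee mechanism, reductive work-up) cleaves the electron-rich trisubstituted alkene much faster than the vinyl group, leaves the bought C7 centre untouched and gives the C4a aldehyde as its lactol.

Step 2
Reactants: 5 (5S)-5-ethenyl-5-methyloxolan-2-ol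
Product: 6 (3S)-3-methylhept-1-en-6-yn-3-ol
Conditions: dimethyl (1-diazo-2-oxopropyl)phosphonate, K2CO3, MeOH, 0 °C → rt
Reagents that add atoms: dimethyl (1-diazo-2-oxopropyl)phosphonate, CC(=O)C(=[N+]=[N-])P(=O)(OC)OC
Why: Seyferth–Gilbert homologation with the Ohira–Bestmann reagent acts on the open hydroxy-aldehyde form of the lactol under mild base and adds C4 as the alkyne terminus.

Step 3
Reactants: 6 (3S)-3-methylhept-1-en-6-yn-3-ol
Product: 8 methyl (6S)-6-methyl-6-[(triethylsilyl)oxy]oct-7-en-2-ynoate, via silyl ether alkyne 7 (not isolated)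
Conditions: n-BuLi (1.0 equiv), THF, −78 °C; Et3SiOTf, −78 → 0 °C; n-BuLi (1.1 equiv), −78 °C; ClCO2Me, −78 → −20 °C
Reagents that add atoms: triethylsilyl trifluoromethanesulfonate, CC[Si](CC)(CC)OS(=O)(=O)C(F)(F)F; methyl chloroformate, COC(=O)Cl
Why: The alkoxide forms first and is O-silylated, then the lithium acetylide is C-acylated to add C3, and the silyl ether blocks later oxa-Michael closure of O7 onto C4a.

Step 4
Reactants: 2 2,3-O-isopropylidene-D-erythronolactone
Product: 9 2-[(4R,5R)-5-(hydroxymethyl)-2,2-dimethyl-1,3-dioxolan-4-yl]propan-2-ol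
Conditions: MeMgBr (3 equiv), THF, 0 °C → rt; H2O
Reagents that add atoms: methylmagnesium bromide, C[Mg]Br
Why: Double Grignard addition to the lactone carbonyl builds the C15 dimethyl carbinol while C13 and C14 are carried over unchanged from the sugar.

Step 5
Reactants: 9 2-[(4R,5R)-5-(hydroxymethyl)-2,2-dimethyl-1,3-dioxolan-4-yl]propan-2-ol
Product: 10 (4R,5R)-2,2-dimethyl-4-{2-[(triethylsilyl)oxy]propan-2-yl}-5-{[(triethylsilyl)oxy]methyl}-1,3-dioxolane
Conditions: Et3SiOTf (2.3 equiv), 2,6-lutidine, CH2Cl2, −78 → 0 °C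
Reagents that add atoms: triethylsilyl trifluoromethanesulfonate, CC[Si](CC)(CC)OS(=O)(=O)C(F)(F)F
Why: The silyl triflate silylates both the primary and the hindered tertiary hydroxyl, which prevents lactol formation once C12 is an aldehyde.

Step 6
Reactants: 10 (4R,5R)-2,2-dimethyl-4-{2-[(triethylsilyl)oxy]propan-2-yl}-5-{[(triethylsilyl)oxy]methyl}-1,3-dioxolane
Product: 11 (4S,5R)-2,2-dimethyl-5-{2-[(triethylsilyl)oxy]propan-2-yl}-1,3-dioxolane-4-carbaldehyde
Conditions: (COCl)2, DMSO, CH2Cl2, −78 → −40 °C; i-Pr2NEt, −78 → 0 °C; used crude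
Reagents that add atoms: none
Why: Swern conditions cleave and oxidise a primary triethylsilyl ether directly to the aldehyde while the tertiary silyl ether survives, and the hindered amine at low temperature limits epimerisation of the cis-dioxolane aldehyde.

Step 7
Reactants: 8 methyl (6S)-6-methyl-6-[(triethylsilyl)oxy]oct-7-en-2-ynoate; 11 (4S,5R)-2,2-dimethyl-5-{2-[(triethylsilyl)oxy]propan-2-yl}-1,3-dioxolane-4-carbaldehyde
Product: 13 Z-allylic alcohol (2Z; 12R; Morita–Baylis–Hillman-type adduct), via α-alumino enoate 12 (not isolated)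
Conditions: i-Bu2AlH, N-methylmorpholine N-oxide, THF, 0 °C; 8, 0 °C → rt; then 11, 0 °C → rt; sat. aq. NH4Cl; chromatography removes the minor 12S epimer
Reagents that add atoms: none
Why: Conjugate hydroalumination gives an aluminium allenolate whose aldol addition (vinylalumination, a reductive aldol) occurs anti to the β-substituent to give the Z-enoate and on the Felkin–Anh face of the α-alkoxy aldehyde, so the bought C13 centre sets 12R (12,13-anti).

Step 8
Reactants: 3 3-chloro-2-(chloromethyl)prop-1-ene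
Product: 14 2-(chloromethyl)penta-1,4-diene
Conditions: CH2=CHMgBr (0.4 equiv relative to 3), CuI (5 mol%), THF, −30 → 0 °C; distillation
Reagents that add atoms: vinylmagnesium bromide, C=C[Mg]Br
Why: Copper-catalysed allylic substitution of one chloride (SN2 and SN2' give the same product) is kept to mono-coupling by the excess of the dichloride.

Step 9
Reactants: 14 2-(chloromethyl)penta-1,4-diene
Product: 16 3-methylidenehex-5-enoic acid, via allylic Grignard reagent 15 (not isolated)
Conditions: Mg, THF, 0 °C (slow addition); CO2, −40 °C → rt; aq. HCl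
Reagents that add atoms: carbon dioxide, O=C=O
Why: Carboxylation of the 2-substituted allylic Grignard reagent gives the same β,γ-unsaturated acid from either allyl terminus.

Step 10
Reactants: 13 Z-allylic alcohol; 16 3-methylidenehex-5-enoic acid
Product: 17 C12 3-methylidenehex-5-enoate ester of 13
Conditions: N,N'-diisopropylcarbodiimide, DMAP (5 mol%), CH2Cl2, 0 °C
Reagents that add atoms: none
Why: Steglich esterification acylates the only free hydroxyl, and low DMAP loading at 0 °C keeps the β,γ-unsaturated acyl group out of conjugation.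

Step 11
Reactants: 17 C12 3-methylidenehex-5-enoate ester
Product: 20 Claisen acid (4aS,11aR; C4=C12 Z), via silyl ketene acetal 18 (not isolated), via trimethylsilyl ester 19 (not isolated)
Conditions: LiN(SiMe3)2, Me3SiCl, THF/DMPU (4:1), −78 °C → rt, then 40 °C; aq. citric acid
Reagents that add atoms: none
Why: In this Ireland–Claisen [3,3]-sigmatropic rearrangement the most acidic allylic α-CH2 gives the Z(O) dienolate, and a chair transition state with C13 equatorial transfers 12R to 4aS and 11aR (syn pair, trans on the future ring) while forming C4=C12 with C13 cis to the ester.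

Step 12
Reactants: 20 Claisen acid
Product: 22 primary alcohol (C1 CH2OH; methyl ester, silyl ethers and acetonide retained), via mixed carbonic anhydride 21 (not isolated)
Conditions: i-BuOCOCl, N-methylmorpholine, THF, −15 °C; NaBH4, H2O, 0 °C, 15 min
Reagents that add atoms: none
Why: Borohydride reduces only the activated mixed anhydride, leaving the conjugated methyl ester, the alkenes and the protecting groups untouched, and the short cold contact avoids epimerisation at C11a.

Step 13
Reactants: 22 primary alcohol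
Product: 23 acyclic butenolide tetraol
Conditions: AcOH/H2O/THF (3:1:1), 45 °C
Reagents that add atoms: none
Why: Mild aqueous acid removes both silyl ethers and the acetonide without ionising the tertiary allylic alcohol, and the freed O13–H, held cis to the ester, lactonises at once to the butenolide with C13 and C14 unchanged.

Step 14
Reactants: 23 acyclic butenolide tetraol
Product: 24 (Z)-cyclononenol (nine-membered ring closed at C8=C9)
Conditions: Hoveyda–Grubbs second-generation catalyst [RuCl2(=CH-C6H4-2-O-i-Pr)(SIMes)] (10 mol%), 1,4-benzoquinone (20 mol%), CH2Cl2 (1 mM), reflux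
Reagents that add atoms: none
Why: In this ring-closing metathesis the ruthenium alkylidene forms at the allyl terminus and closes onto the free vinyl carbinol (as in the facile metathesis of linalool itself), the 1,1-disubstituted and butenolide alkenes are inert, and ring size enforces Z.

Step 15
Reactants: 24 (Z)-cyclononenol
Product: 25 target, (5R)-5-[(1R)-1,2-dihydroxy-2-methylpropyl]-3-[(1R,2S,5S,6R,9R)-2-hydroxy-6-(hydroxymethyl)-2-methyl-7-methylidene-10-oxabicyclo[7.1.0]decan-5-yl]furan-2(5H)-one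
Conditions: VO(acac)2 (5 mol%), t-BuOOH (1.2 equiv, decane), CH2Cl2, 0 °C
Reagents that add atoms: tert-butyl hydroperoxide, CC(C)(C)OO
Why: Hydroxyl-directed epoxidation through the vanadate ester of the tertiary allylic alcohol delivers oxygen to the alkene face syn to O7–H (cis-epoxy alcohol, as for medium-ring Z-cycloalkenols), giving 8R,9R from the bought 7S centre, and the allylic alkene reacts faster than the homoallylic methylidene.

## Compound list

1 | (S)-(+)-linalool, (3S)-3,7-dimethylocta-1,6-dien-3-ol | C=C[C@@](C)(O)CCC=C(C)C | starting material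
2 | 2,3-O-isopropylidene-D-erythronolactone, (3aR,6aR)-2,2-dimethyldihydrofuro[3,4-d][1,3]dioxol-4(3aH)-one | CC1(C)O[C@@H]2COC(=O)[C@@H]2O1 | starting material
3 | 3-chloro-2-(chloromethyl)prop-1-ene | C=C(CCl)CCl | starting material
4 | 5-[(3S)-3-hydroxy-3-methylpent-4-en-1-yl]-3,3-dimethyl-1,2,4-trioxolane (secondary ozonide, epimers at the ring CH) | C=C[C@@](C)(O)CCC1OOC(C)(C)O1 | intermediate
5 | (5S)-5-ethenyl-5-methyloxolan-2-ol (anomer mixture; ring form of (4S)-4-hydroxy-4-methylhex-5-enal) | C=C[C@]1(C)CCC(O)O1 | intermediate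
6 | (3S)-3-methylhept-1-en-6-yn-3-ol | C=C[C@@](C)(O)CCC#C | intermediate
7 | triethyl{[(3S)-3-methylhept-1-en-6-yn-3-yl]oxy}silane | C=C[C@@](C)(O[Si](CC)(CC)CC)CCC#C | intermediate
8 | methyl (6S)-6-methyl-6-[(triethylsilyl)oxy]oct-7-en-2-ynoate | C=C[C@@](C)(O[Si](CC)(CC)CC)CCC#CC(=O)OC | intermediate
9 | 2-[(4R,5R)-5-(hydroxymethyl)-2,2-dimethyl-1,3-dioxolan-4-yl]propan-2-ol | CC1(C)O[C@H](CO)[C@H](C(C)(C)O)O1 | intermediate
10 | (4R,5R)-2,2-dimethyl-4-{2-[(triethylsilyl)oxy]propan-2-yl}-5-{[(triethylsilyl)oxy]methyl}-1,3-dioxolane | CC1(C)O[C@H](CO[Si](CC)(CC)CC)[C@H](C(C)(C)O[Si](CC)(CC)CC)O1 | intermediate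
11 | (4S,5R)-2,2-dimethyl-5-{2-[(triethylsilyl)oxy]propan-2-yl}-1,3-dioxolane-4-carbaldehyde | CC1(C)O[C@H](C=O)[C@H](C(C)(C)O[Si](CC)(CC)CC)O1 | intermediate
12 | methyl (6S)-2-(diisobutylalumanyl)-6-methyl-6-[(triethylsilyl)oxy]octa-2,7-dienoate (C-bound form of the aluminium allenolate) | COC(=O)C(=CCC[C@](C)(O[Si](CC)(CC)CC)C=C)[Al](CC(C)C)CC(C)C | intermediate
13 | methyl (2Z,6S)-2-{(R)-[(4R,5R)-2,2-dimethyl-5-{2-[(triethylsilyl)oxy]propan-2-yl}-1,3-dioxolan-4-yl](hydroxy)methyl}-6-methyl-6-[(triethylsilyl)oxy]octa-2,7-dienoate | COC(=O)/C(=C\CC[C@](C)(O[Si](CC)(CC)CC)C=C)[C@@H](O)[C@H]1OC(C)(C)O[C@H]1C(C)(C)O[Si](CC)(CC)CC | intermediate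
14 | 2-(chloromethyl)penta-1,4-diene | C=CCC(=C)CCl | intermediate
15 | chlorido(2-methylidenepent-4-en-1-yl)magnesium | C=CCC(=C)C[Mg]Cl | intermediate
16 | 3-methylidenehex-5-enoic acid | C=CCC(=C)CC(=O)O | intermediate
17 | ester of 13 at O12 with 3-methylidenehex-5-enoic acid (2Z, 6S, 12R, dioxolane 4R,5R) | COC(=O)/C(=C\CC[C@](C)(O[Si](CC)(CC)CC)C=C)[C@@H](OC(=O)CC(=C)CC=C)[C@H]1OC(C)(C)O[C@H]1C(C)(C)O[Si](CC)(CC)CC | intermediate
18 | (Z)-O-trimethylsilyl ketene acetal of 17 (C11 cis to OSiMe3) | COC(=O)/C(=C\CC[C@](C)(O[Si](CC)(CC)CC)C=C)[C@@H](O/C(O[Si](C)(C)C)=C/C(=C)CC=C)[C@H]1OC(C)(C)O[C@H]1C(C)(C)O[Si](CC)(CC)CC | intermediate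
19 | trimethylsilyl ester of acid 20 | C[Si](C)(C)OC(=O)[C@@H](C(=C)CC=C)[C@H](CC[C@](C)(O[Si](CC)(CC)CC)C=C)/C(C(=O)OC)=C/[C@H]1OC(C)(C)O[C@H]1C(C)(C)O[Si](CC)(CC)CC | intermediate
20 | (2R,3S,4Z)-5-[(4R,5R)-2,2-dimethyl-5-{2-[(triethylsilyl)oxy]propan-2-yl}-1,3-dioxolan-4-yl]-4-(methoxycarbonyl)-3-{(3S)-3-methyl-3-[(triethylsilyl)oxy]pent-4-en-1-yl}-2-(penta-1,4-dien-2-yl)pent-4-enoic acid | OC(=O)[C@@H](C(=C)CC=C)[C@H](CC[C@](C)(O[Si](CC)(CC)CC)C=C)/C(C(=O)OC)=C/[C@H]1OC(C)(C)O[C@H]1C(C)(C)O[Si](CC)(CC)CC | intermediate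
21 | isobutyl carbonic mixed anhydride of acid 20 | CC(C)COC(=O)OC(=O)[C@@H](C(=C)CC=C)[C@H](CC[C@](C)(O[Si](CC)(CC)CC)C=C)/C(C(=O)OC)=C/[C@H]1OC(C)(C)O[C@H]1C(C)(C)O[Si](CC)(CC)CC | intermediate
22 | methyl (2Z,3S,4R)-2-{[(4R,5R)-2,2-dimethyl-5-{2-[(triethylsilyl)oxy]propan-2-yl}-1,3-dioxolan-4-yl]methylidene}-4-(hydroxymethyl)-5-methylidene-3-{(3S)-3-methyl-3-[(triethylsilyl)oxy]pent-4-en-1-yl}oct-7-enoate | OC[C@@H](C(=C)CC=C)[C@H](CC[C@](C)(O[Si](CC)(CC)CC)C=C)/C(C(=O)OC)=C/[C@H]1OC(C)(C)O[C@H]1C(C)(C)O[Si](CC)(CC)CC | intermediate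
23 | (5R)-5-[(1R)-1,2-dihydroxy-2-methylpropyl]-3-[(3S,6S,7R)-3-hydroxy-7-(hydroxymethyl)-3-methyl-8-methylideneundeca-1,10-dien-6-yl]furan-2(5H)-one | C=CCC(=C)[C@H](CO)[C@H](CC[C@](C)(O)C=C)C1=C[C@H]([C@@H](O)C(C)(C)O)OC1=O | intermediate
24 | (5R)-5-[(1R)-1,2-dihydroxy-2-methylpropyl]-3-[(1S,4S,5Z,9R)-4-hydroxy-9-(hydroxymethyl)-4-methyl-8-methylidenecyclonon-5-en-1-yl]furan-2(5H)-one | C=C1C/C=C\[C@@](C)(O)CC[C@H](C2=C[C@H]([C@@H](O)C(C)(C)O)OC2=O)[C@H]1CO | intermediate
25 | (5R)-5-[(1R)-1,2-dihydroxy-2-methylpropyl]-3-[(1R,2S,5S,6R,9R)-2-hydroxy-6-(hydroxymethyl)-2-methyl-7-methylidene-10-oxabicyclo[7.1.0]decan-5-yl]furan-2(5H)-one (CNP0411123.2) | C=C1C[C@H]2O[C@H]2[C@@](C)(O)CC[C@H](C2=C[C@H]([C@@H](O)C(C)(C)O)OC2=O)[C@H]1CO | target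

## Step count and risks

Total steps: 15. Longest linear sequence: 10 steps (steps 1, 2, 3, 7, 10, 11, 12, 13, 14, 15).

Most likely to fail:

Step 14 (nine-membered ring-closing metathesis). The acyclic precursor may oligomerise, or the vinyl carbinol may close on the C11 methylidene to give a seven-membered ring. The fallback sets out from 22 and comes back at 24, using a temporary six-membered lactone to hold the two chains gauche before metathesis. Treatment of 22 with n-Bu4NF in THF removes both silyl groups and lets the C1 alkoxide close onto the methyl ester, giving the α-alkylidene δ-lactone diol F3. Ring-closing metathesis of this conformationally biased substrate with the same ruthenium catalyst gives the trans-fused bicyclic lactone F4. Warm aqueous acetic acid, with catalytic camphorsulfonic acid if needed, then removes the acetonide and lets O13 translactonise onto C3 to give butenolide 24.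

Step 7 (vinylalumination–aldol). The β-substituted ynoate may hydroaluminate slowly, and the enoate geometry or the C12 selectivity with the hindered aldehyde may be poor. The fallback sets out from 6 and 11 and comes back at 13. Alcohol 6 is silylated (Et3SiOTf, 2,6-lutidine) to 7, which is isolated this time. Its lithium acetylide (n-BuLi, THF, −78 °C) adds to 11 under Felkin–Anh control to give the propargylic alcohol F1. Hydroxyl-directed trans-hydrostannation (Bu3SnH, [Cp*RuCl]4) places tin on C4 and hydrogen on C4a on opposite faces, giving the (Z)-α-stannyl allylic alcohol F2. Methoxycarbonylation (CO, MeOH, Pd(OAc)2, Ph3As, 1,4-benzoquinone, catalytic CF3CO2H) then gives 13 with the ester cis to C5 by construction.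

Step 15 (chemoselective directed epoxidation). The free C1 hydroxyl is homoallylic to the C11 methylidene and could direct a competing epoxidation, and the tertiary alcohol binds vanadium slowly. The fallback sets out from 24 and comes back at 25. The primary hydroxyl is masked selectively (t-BuMe2SiCl, imidazole, 0 °C) to give the silyl ether F5. The same VO(acac)2/t-BuOOH epoxidation, now with only O7–H able to direct, gives the epoxy silyl ether F6. HF·pyridine in THF removes the silyl group to give 25.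

## Further compounds

F1 | step 7 | (1R,6S)-1-[(4R,5R)-2,2-dimethyl-5-{2-[(triethylsilyl)oxy]propan-2-yl}-1,3-dioxolan-4-yl]-6-methyl-6-[(triethylsilyl)oxy]oct-7-en-2-yn-1-ol | C=C[C@@](C)(O[Si](CC)(CC)CC)CCC#C[C@@H](O)[C@H]1OC(C)(C)O[C@H]1C(C)(C)O[Si](CC)(CC)CC
F2 | step 7 | (1S,2Z,6S)-1-[(4R,5R)-2,2-dimethyl-5-{2-[(triethylsilyl)oxy]propan-2-yl}-1,3-dioxolan-4-yl]-6-methyl-2-(tributylstannyl)-6-[(triethylsilyl)oxy]octa-2,7-dien-1-ol (same spatial arrangement at C12 as in 13) | C=C[C@@](C)(O[Si](CC)(CC)CC)CC/C=C(\[Sn](CCCC)(CCCC)CCCC)[C@@H](O)[C@H]1OC(C)(C)O[C@H]1C(C)(C)O[Si](CC)(CC)CC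
F3 | step 14 | (3Z,4S,5R)-3-{[(4R,5R)-5-(2-hydroxypropan-2-yl)-2,2-dimethyl-1,3-dioxolan-4-yl]methylidene}-4-[(3S)-3-hydroxy-3-methylpent-4-en-1-yl]-5-(penta-1,4-dien-2-yl)oxan-2-one | O=C1OC[C@@H](C(=C)CC=C)[C@H](CC[C@](C)(O)C=C)/C1=C/[C@H]2OC(C)(C)O[C@H]2C(C)(C)O
F4 | step 14 | trans-fused δ-lactone/(Z)-cyclononene from metathesis of F3 (C1–O–C3 lactone, exocyclic C4=C12 Z, acetonide retained, 4aS,7S,11aR) | O=C1OC[C@H]2C(=C)C/C=C\[C@@](C)(O)CC[C@@H]2/C1=C/[C@H]3OC(C)(C)O[C@H]3C(C)(C)O
F5 | step 15 | C1 O-tert-butyldimethylsilyl ether of 24 | C=C1C/C=C\[C@@](C)(O)CC[C@H](C2=C[C@H]([C@@H](O)C(C)(C)O)OC2=O)[C@H]1CO[Si](C)(C)C(C)(C)C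
F6 | step 15 | C1 O-tert-butyldimethylsilyl ether of 25 | C=C1C[C@H]2O[C@H]2[C@@](C)(O)CC[C@H](C2=C[C@H]([C@@H](O)C(C)(C)O)OC2=O)[C@H]1CO[Si](C)(C)C(C)(C)C
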